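**Plan**
- Retrosynthesis: the C1'–C2' bond between the ring CH2 and the alkenyl chain is cut first (iodomethyl enone 15 + alkenyl iodide 20), then the ring bonds C1–C2 and C5–C6 (diene 4 + nitroalkene 8).
- Enabling feature: with the ring numbered C1 (C=O), C2 (C–OMe), C3, C4 (CH–OH), C5 (CH–chain), C6 (CH–CH3), the C1/C6 pair is a masked-ketone-plus-methyl two-carbon unit, i.e. (E)-1-nitropropene. C2–C5 is a four-carbon unit with oxygen at C2, i.e. a 1-methoxydiene, and its cycloadduct keeps a C3=C4 alkene through which oxygen can be placed on C4.
- Forward: the diene is made from glutaconaldehyde potassium salt and the nitroalkene from nitromethane. The Diels–Alder reaction closes the only ring; directed epoxidation, then a Nef reaction with epoxide opening, give the hydroxy methoxy-enone, and the chain is attached last by nickel coupling.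
- Stereochemistry: C5 and C6 come from the catalyst-controlled endo cycloaddition, C4 from hydroxyl-directed epoxidation cis to the C5 arm. The 2'E alkene comes from syn-carboalumination and the 6'E alkene from geranylacetone.

Key step: step 6

Convention: ring atoms keep the target numbering throughout (C1' = exocyclic carbon on C5); α is the ring face carrying the C5 substituent, β the opposite face.

Assumption: the bis-thiourea is used as the enantiomer that, by shielding one nitroalkene face, delivers 9.

**Step 1**
Reactants: 1 glutaconaldehyde potassium salt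
Product: 2 (2E,4E)-5-methoxypenta-2,4-dienal
Conditions: Me2SO4, DMF, 0 °C → rt
Reagents that add atoms: dimethyl sulfate, COS(=O)(=O)OC
Why: O-alkylation of the delocalised enolate by a hard methylating agent in a dipolar aprotic solvent should give the push–pull dienal, the all-trans anion carrying its geometry into the (2E,4E) enol ether.

**Step 2**
Reactants: 2 (2E,4E)-5-methoxypenta-2,4-dienal
Product: 3 (2E,4E)-5-methoxypenta-2,4-dien-1-ol
Conditions: i-Bu2AlH, CH2Cl2, −78 °C; aq. potassium sodium tartrate
Reagents that add atoms: none
Why: 1,2-hydride reduction of the conjugated aldehyde at low temperature with a non-acidic work-up should leave the acid-labile dienyl ether and both E double bonds untouched.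

**Step 3**
Reactants: 3 (2E,4E)-5-methoxypenta-2,4-dien-1-ol
Product: 4 tert-butyl{[(2E,4E)-5-methoxypenta-2,4-dien-1-yl]oxy}dimethylsilane, i.e. the (1E,3E)-1-methoxy-5-silyloxypenta-1,3-diene
Conditions: TBSCl, imidazole, CH2Cl2, 0 °C
Reagents that add atoms: tert-butyldimethylsilyl chloride, CC(C)(C)[Si](C)(C)Cl
Why: imidazole-buffered silylation of the primary allylic alcohol caps the hydroxyl that would otherwise ionise the dienyl ether and does not affect the alkene geometry.

**Step 4**
Reactants: 5 nitromethane (excess); 6 acetaldehyde
Product: 7 1-nitropropan-2-ol (racemic)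
Conditions: KOH (cat.), MeOH, 0 °C; AcOH quench
Reagents that add atoms: none
Why: base-catalysed Henry (nitroaldol) addition; the carbinol centre is racemic and is destroyed in step 5.

**Step 5**
Reactants: 7 1-nitropropan-2-ol
Product: 8 (E)-1-nitroprop-1-ene
Conditions: phthalic anhydride, 150–180 °C, reduced pressure, product distilled out
Reagents that add atoms: none
Why: dehydration of a β-nitro alcohol by phthalic anhydride with continuous distillation is the classical nitroalkene preparation and should deliver the thermodynamically preferred E isomer.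

**Step 6**
Reactants: 4 (1E,3E)-1-methoxy-5-silyloxypenta-1,3-diene; 8 (E)-1-nitroprop-1-ene
Product: 9 endo adduct tert-butyl{[(1S,4R,5S,6R)-4-methoxy-6-methyl-5-nitrocyclohex-2-en-1-yl]methoxy}dimethylsilane (target numbering: 1α-NO2, 2α-OMe, 5α-CH2OTBS, 6β-CH3, C3=C4)
Conditions: 1,1'-(trans-cyclohexane-1,2-diyl)bis{3-[3,5-bis(trifluoromethyl)phenyl]thiourea} (10–20 mol %, enantiomer chosen for the configuration of 9), toluene, 4 Å MS, −40 → −20 °C
Reagents that add atoms: none
Why: Proposed new method: the thiourea N–H groups bind the nitro oxygens of 8, lowering its LUMO and covering one face, so that diene 4 adds in a normal-demand, concerted but asynchronous [4+2] cycloaddition in which the C5–C6 bond (diene terminus to the nitroalkene β-carbon) runs ahead of C1–C2. The closest known reaction types are the uncatalysed thermal Diels–Alder reaction of nitroalkenes with 1-alkoxydienes and hydrogen-bond-donor catalysis of enantioselective nitroalkene cycloadditions and conjugate additions. The six-membered carbocycle closes by suprafacial [4+2] cycloaddition, both ring bonds forming in the same step. C2 and C5 come out cis because both diene termini are E, C1 and C6 trans because the dienophile is E, the nitro group lies cis to methoxy through the endo transition state, and the absolute sense (C5 and C6 being the centres that reach the target) is set by the catalyst-shielded nitroalkene face. The step needs ortho regiochemistry, endo selectivity and high facial selectivity; the first follows from the large HOMO coefficient at the diene carbon remote from methoxy meeting the electrophilic β-carbon of the nitroalkene, the second from the nitro group's endo preference reinforced by the bound donor, and the third rests on the catalyst alone, the uncatalysed background being suppressed by the low temperature.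

**Step 7**
Reactants: 9 endo adduct
Product: 10 [(1S,4R,5S,6R)-4-methoxy-6-methyl-5-nitrocyclohex-2-en-1-yl]methanol
Conditions: HF·pyridine, pyridine, THF, 0 °C → rt
Reagents that add atoms: none
Why: fluoride-mediated desilylation under non-basic conditions should free the primary alcohol without deprotonating the acidic C1–H, the allylic methyl ether and nitro group being inert.

**Step 8**
Reactants: 10 homoallylic alcohol
Product: 11 3α,4α-epoxide of 10 (target numbering: 1α-NO2, 2α-OMe, 3α,4α-epoxy, 5α-CH2OH, 6β-CH3)
Conditions: VO(acac)2 (5 mol %), t-BuOOH (decane), CH2Cl2, 0 °C → rt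
Reagents that add atoms: tert-butyl hydroperoxide, CC(C)(C)OO
Why: hydroxyl-directed vanadium-catalysed epoxidation of a cyclic homoallylic alcohol, in which the alkoxide-bound pentavalent vanadium peroxide delivers oxygen to the α face of C3=C4, placing the C4–O bond cis to the C5 arm as the target requires.

**Step 9**
Reactants: 11 epoxy nitro alcohol
Product: 14 (4R,5S,6R)-4-hydroxy-5-(hydroxymethyl)-2-methoxy-6-methylcyclohex-2-en-1-one (4α-OH; 5α-CH2OH; 6β-CH3), via potassium nitronate 12 (not isolated), via epoxy ketone 13 (not isolated)
Conditions: KOt-Bu (1.05 equiv), THF, 0 °C; dimethyldioxirane (acetone), −20 → 0 °C; then DBU, CH2Cl2, 0 °C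
Reagents that add atoms: dimethyldioxirane, CC1(C)OO1
Why: oxidative Nef reaction of the nitronate gives the C1 ketone, whose C2 enolate then opens the β,γ-epoxide at C3 (E1cB) to the C2=C3 methoxy-enone without touching the C4–O bond, while C6 keeps its thermodynamically preferred trans relation to C5.

**Step 10**
Reactants: 14 diol enone
Product: 15 (4S,5R,6R)-4-hydroxy-5-(iodomethyl)-2-methoxy-6-methylcyclohex-2-en-1-one
Conditions: I2, PPh3, imidazole, THF, 0 °C
Reagents that add atoms: iodine, II
Why: Appel-type iodination should select the unhindered primary alcohol over the hindered secondary allylic one under near-neutral conditions that do not enolise the ketone.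

**Step 11**
Reactants: 16 geranylacetone
Product: 18 (E)-6,10-dimethylundeca-5,9-dien-1-yne, via enol phosphate 17 (not isolated)
Conditions: LiN(i-Pr)2 (1.05 equiv), THF, −78 °C; ClP(O)(OEt)2, −78 °C → rt; LiN(i-Pr)2 (2.3 equiv), −78 °C → rt; aq. NH4Cl
Reagents that add atoms: none
Why: kinetic enolisation at the methyl group, O-phosphorylation and base-induced elimination of diethyl phosphate from the terminal enol phosphate is the standard methyl ketone to terminal alkyne conversion and leaves the 5E alkene untouched.

**Step 12**
Reactants: 18 terminal alkyne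
Product: 20 (1E,5E)-1-iodo-2,6,10-trimethylundeca-1,5,9-triene, via alkenylalane 19 (not isolated)
Conditions: AlMe3 (2 equiv), Cp2ZrCl2 (25 mol %), CH2Cl2, 0 °C → rt; I2, THF, −30 → 0 °C
Reagents that add atoms: trimethylaluminium, C[Al](C)C; iodine, II
Why: Negishi carboalumination adds methyl and aluminium syn across the alkyne with methyl on the internal carbon, and iodinolysis with retention then fixes the E trisubstituted alkenyl iodide.

**Step 13**
Reactants: 15 iodomethyl enone; 20 alkenyl iodide (2 equiv)
Product: 21 target, (4R,5R,6R)-4-hydroxy-2-methoxy-6-methyl-5-[(2E,6E)-3,7,11-trimethyldodeca-2,6,10-trien-1-yl]cyclohex-2-en-1-one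
Conditions: NiBr2(MeOCH2CH2OMe) (10 mol %), 4,4'-di-tert-butyl-2,2'-bipyridine (12 mol %), Zn dust, NaI, DMA, rt
Reagents that add atoms: none
Why: nickel-catalysed reductive cross-electrophile coupling, in which zerovalent nickel inserts into the C(sp2)–I bond, the primary alkyl iodide enters as a radical and reductive elimination forms C1'–C2' with retention of alkene geometry, the free hydroxyl and the enone needing no protection.

**Compound list**
1 | glutaconaldehyde potassium salt, potassium (1E,3E)-5-oxopenta-1,3-dien-1-olate | [K+].[O-]/C=C/C=C/C=O | starting material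
2 | (2E,4E)-5-methoxypenta-2,4-dienal | CO/C=C/C=C/C=O | intermediate
3 | (2E,4E)-5-methoxypenta-2,4-dien-1-ol | CO/C=C/C=C/CO | intermediate
4 | tert-butyl{[(2E,4E)-5-methoxypenta-2,4-dien-1-yl]oxy}dimethylsilane | CO/C=C/C=C/CO[Si](C)(C)C(C)(C)C | intermediate
5 | nitromethane | C[N+](=O)[O-] | starting material
6 | acetaldehyde | CC=O | starting material
7 | 1-nitropropan-2-ol (racemic) | CC(O)C[N+](=O)[O-] | intermediate
8 | (E)-1-nitroprop-1-ene | C/C=C/[N+](=O)[O-] | intermediate
9 | tert-butyl{[(1S,4R,5S,6R)-4-methoxy-6-methyl-5-nitrocyclohex-2-en-1-yl]methoxy}dimethylsilane (1α-NO2, 2α-OMe, 5α-CH2OTBS, 6β-CH3) | CO[C@@H]1C=C[C@H](CO[Si](C)(C)C(C)(C)C)[C@@H](C)[C@@H]1[N+](=O)[O-] | intermediate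
10 | [(1S,4R,5S,6R)-4-methoxy-6-methyl-5-nitrocyclohex-2-en-1-yl]methanol | CO[C@@H]1C=C[C@H](CO)[C@@H](C)[C@@H]1[N+](=O)[O-] | intermediate
11 | 3α,4α-epoxide of 10 (1α-NO2, 2α-OMe, 5α-CH2OH, 6β-CH3) | CO[C@@H]1[C@@H]2O[C@@H]2[C@H](CO)[C@@H](C)[C@@H]1[N+](=O)[O-] | intermediate
12 | potassium nitronate of 11 (C1=NO2K) | CO[C@@H]1[C@@H]2O[C@@H]2[C@H](CO)[C@@H](C)C1=[N+]([O-])[O-].[K+] | intermediate
13 | epoxy ketone: 3α,4α-epoxy-5α-(hydroxymethyl)-2α-methoxy-6β-methylcyclohexan-1-one | CO[C@@H]1[C@@H]2O[C@@H]2[C@H](CO)[C@@H](C)C1=O | intermediate
14 | (4R,5S,6R)-4-hydroxy-5-(hydroxymethyl)-2-methoxy-6-methylcyclohex-2-en-1-one | COC1=C[C@H](O)[C@H](CO)[C@@H](C)C1=O | intermediate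
15 | (4S,5R,6R)-4-hydroxy-5-(iodomethyl)-2-methoxy-6-methylcyclohex-2-en-1-one | COC1=C[C@H](O)[C@H](CI)[C@@H](C)C1=O | intermediate
16 | geranylacetone, (E)-6,10-dimethylundeca-5,9-dien-2-one | CC(=O)CC/C=C(\C)CCC=C(C)C | starting material
17 | diethyl (E)-6,10-dimethylundeca-1,5,9-trien-2-yl phosphate | C=C(CC/C=C(\C)CCC=C(C)C)OP(=O)(OCC)OCC | intermediate
18 | (E)-6,10-dimethylundeca-5,9-dien-1-yne | C#CCC/C=C(\C)CCC=C(C)C | intermediate
19 | dimethyl[(1E,5E)-2,6,10-trimethylundeca-1,5,9-trien-1-yl]alane | C[Al](C)/C=C(\C)CC/C=C(\C)CCC=C(C)C | intermediate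
20 | (1E,5E)-1-iodo-2,6,10-trimethylundeca-1,5,9-triene | I/C=C(\C)CC/C=C(\C)CCC=C(C)C | intermediate
21 | (4R,5R,6R)-4-hydroxy-2-methoxy-6-methyl-5-[(2E,6E)-3,7,11-trimethyldodeca-2,6,10-trien-1-yl]cyclohex-2-en-1-one (CNP0534154.1) | COC1=C[C@H](O)[C@H](C/C=C(\C)CC/C=C(\C)CCC=C(C)C)[C@@H](C)C1=O | target

**Totals**
Total step count: 13. Longest linear sequence: 9 steps (1, 2, 3, 6, 7, 8, 9, 10, 13); the nitroalkene (steps 4, 5) and the alkenyl iodide (steps 11, 12) are made in parallel.

**Steps most likely to fail**

Step 6. The hydrogen-bond donor may discriminate the nitroalkene faces poorly, the uncatalysed background cycloaddition may erode the enantiomeric purity, or the nitroalkene may be diverted into an inverse-demand hetero-cycloaddition with the enol ether double bond. Fallback, setting out from 4 and 8: the uncatalysed thermal cycloaddition (toluene, 60–80 °C, a trace of 2,6-di-tert-butyl-4-methylphenol as polymerisation inhibitor) is a known reaction type. It should give the endo adduct as the racemate, i.e. 9 together with its mirror image ent-9 F1. The two are separated by preparative chromatography on a chiral stationary phase (amylose tris(3,5-dimethylphenylcarbamate)), and the route is rejoined at 9.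

Step 9. The nitronate may expel the neighbouring methoxide (E1cB) or attack the epoxide before oxygen transfer, and prolonged base may dehydrate the hydroxy-enone towards a phenol. Fallback, setting out from 11: a reductive Nef reaction on the neutral nitro compound with buffered aqueous TiCl3 (NH4OAc, THF/H2O, rt) generates no nitronate. It proceeds through the oxime F2, whose N–O bond is reduced and whose imine hydrolyses to epoxy ketone 13. Brief treatment with DBU then returns the route at 14.

Step 13. The alkyl radical may be captured by the enone, the alkyl iodide may be reduced to the methyl compound, or homocoupling may outrun cross-coupling. Fallback, setting out from 15: the C4 hydroxyl is silylated (Et3SiCl, imidazole, CH2Cl2, 0 °C) to the triethylsilyl ether F3. Zinc insertion (Zn dust activated with a trace of I2, DMA, 40 °C) gives the alkylzinc iodide F4. Negishi cross-coupling with 20 under Pd(PPh3)4 in THF/DMA forms the silyl-protected coupling product F5 by a polar, non-radical pathway. HF·pyridine then removes the silyl group and the route comes back at 21.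

**Further compounds**
F1 | step 6 | ent-9, tert-butyl{[(1R,4S,5R,6S)-4-methoxy-6-methyl-5-nitrocyclohex-2-en-1-yl]methoxy}dimethylsilane | CO[C@H]1C=C[C@@H](CO[Si](C)(C)C(C)(C)C)[C@H](C)[C@H]1[N+](=O)[O-]
F2 | step 9 | oxime of epoxy ketone 13 (E/Z mixture at C=N) | CO[C@@H]1[C@@H]2O[C@@H]2[C@H](CO)[C@@H](C)C1=NO
F3 | step 13 | C4 triethylsilyl ether of 15 | COC1=C[C@H](O[Si](CC)(CC)CC)[C@H](CI)[C@@H](C)C1=O
F4 | step 13 | alkylzinc iodide from F3 | COC1=C[C@H](O[Si](CC)(CC)CC)[C@H](C[Zn]I)[C@@H](C)C1=O
F5 | step 13 | C4 triethylsilyl ether of 21 | COC1=C[C@H](O[Si](CC)(CC)CC)[C@H](C/C=C(\C)CC/C=C(\C)CCC=C(C)C)[C@@H](C)C1=O
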